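Ring B of the target carries its hydroxyl on C4, bromine on both neighbours C3 and C5, and the CH2 bridge on C1 – exactly the carbonyl carbon, the two alpha carbons and the gamma carbon of a 4-substituted cyclohexanone. Ring B is therefore carried saturated and the route rests on converting that ketone into the 2,6-dibromophenol: fourfold alpha-bromination followed by loss of two HBr forms both C–Br bonds and the aromatic ring in one operation. The precursor is 2-bromo-4-[(4-oxocyclohexyl)methyl]phenyl acetate, whose ring A already holds its single bromine and is deactivated as the acetate. Its skeleton comes from a B-alkyl Suzuki–Miyaura coupling.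

Key step: step 5

Remark: the target is achiral and no numbered compound contains a stereocentre, so no stereochemical control is needed; 9-BBN is written as its monomer.

Step 1
Reactants: 1 8-methylene-1,4-dioxaspiro[4.5]decane; 2 9-borabicyclo[3.3.1]nonane (9-BBN); 3 4-bromoanisole
Product: 5 8-[(4-methoxyphenyl)methyl]-1,4-dioxaspiro[4.5]decane, via alkylborane 4 (not isolated)
Conditions: 1, 2 (1.2 equiv), THF, 0 °C → rt; then 3, Pd(dppf)Cl2 (3 mol %), 3 M aq NaOH (3 equiv), THF, 65 °C
Reagents that add atoms: none
Why: Anti-Markovnikov hydroboration of the 1,1-disubstituted alkene places boron on the exocyclic CH2, and the primary B-alkyl-9-BBN then undergoes B-alkyl Suzuki–Miyaura coupling (oxidative addition of the aryl bromide to zerovalent palladium, hydroxide-assisted transmetalation, reductive elimination); the ketal is inert to aqueous base.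

Step 2
Reactants: 5 8-[(4-methoxyphenyl)methyl]-1,4-dioxaspiro[4.5]decane
Product: 6 8-[(3-bromo-4-methoxyphenyl)methyl]-1,4-dioxaspiro[4.5]decane
Conditions: NBS (1.05 equiv), MeCN, 0 °C → rt, dark
Reagents that add atoms: N-bromosuccinimide, O=C1CCC(=O)N1Br
Why: Electrophilic aromatic bromination of a para-substituted anisole can only go ortho to the methoxy group, the first bromine deactivates the ring against a second one, and the neutral medium leaves the ketal untouched.

Step 3
Reactants: 6 8-[(3-bromo-4-methoxyphenyl)methyl]-1,4-dioxaspiro[4.5]decane
Product: 7 4-[(3-bromo-4-hydroxyphenyl)methyl]cyclohexan-1-one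
Conditions: BBr3 (3 equiv), CH2Cl2, −78 → 0 °C; then H2O, THF, 1 M HCl, rt
Reagents that add atoms: water, O
Why: BBr3 ether cleavage (Lewis-acid activation of the aryl methyl ether, bromide attack on the methyl group) also opens the dioxolane, and the aqueous acid work-up should release both the phenol and the ketone; an isolated ketone and an aryl bromide are known to tolerate this reagent at low temperature.

Step 4
Reactants: 7 4-[(3-bromo-4-hydroxyphenyl)methyl]cyclohexan-1-one
Product: 8 2-bromo-4-[(4-oxocyclohexyl)methyl]phenyl acetate
Conditions: Ac2O (1.5 equiv), pyridine (2 equiv), DMAP (cat.), CH2Cl2, 0 °C → rt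
Reagents that add atoms: acetic anhydride, CC(=O)OC(C)=O
Why: DMAP-catalysed O-acylation of the phenol is fast and selective, since the ketone does not form an enol acetate under these mild basic conditions.

Step 5
Reactants: 8 2-bromo-4-[(4-oxocyclohexyl)methyl]phenyl acetate
Product: 11 2-bromo-4-[(3,5-dibromo-4-hydroxyphenyl)methyl]phenyl acetate, via tetrabromoketone 9 (not isolated), via dibromodienone 10 (not isolated)
Conditions: Br2 (4.2 equiv), HBr (cat.), glacial AcOH, 20 → 45 °C, dark, N2 sweep; evaporate; then Li2CO3 (3 equiv), dry DMF, 90 °C; 1 M HCl work-up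
Reagents that add atoms: bromine, BrBr
Why: HBr-catalysed enolisation toward C3 and C5 of the future ring B lets each enol capture Br2, and the cycle repeats until both alpha carbons are geminal dibromides and no alpha hydrogen remains (9). Li2CO3 in DMF then removes HBr across each alpha–beta bond by E2 elimination to give the cross-conjugated dienone 10, which loses the hydrogen on its sp3 ring carbon in a keto–phenol tautomerisation driven by aromaticity, so that one bromine stays on each carbon flanking the oxygen. The closest known reaction type is the exhaustive alpha-halogenation of a cyclohexanone followed by dehydrohalogenation to a 2,6-dihalophenol. No ring is closed (the six-membered ring already present is aromatised) and no stereocentre is formed. The step needs chemoselectivity for the ketone alpha carbons over ring A and over the benzylic CH2: the enol is far more nucleophilic than ring A, which is deactivated by its acetoxy group and its bromine, the anhydrous acid leaves the acetate in place, and exclusion of light suppresses radical benzylic bromination. The mirror symmetry of the 4-substituted ketone makes the two alpha carbons equivalent, so no regiochemical question arises, and acetyl transfer to the new phenol is disfavoured because the more acidic, hindered 2,6-dibromophenol is the poorer acyl acceptor.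

Step 6
Reactants: 11 2-bromo-4-[(3,5-dibromo-4-hydroxyphenyl)methyl]phenyl acetate
Product: 12 2-bromo-4-[(3,5-dibromo-4-hydroxyphenyl)methyl]phenol (= 2,6-dibromo-4-[(3-bromo-4-hydroxyphenyl)methyl]phenol)
Conditions: K2CO3 (2.5 equiv), MeOH, 0 °C → rt; then 1 M HCl
Reagents that add atoms: none
Why: Base-mediated transesterification (methanolysis) of an aryl acetate is rapid at room temperature and leaves the aryl bromides and the diarylmethane untouched.

Compound list
1 | 8-methylene-1,4-dioxaspiro[4.5]decane | C=C1CCC2(CC1)OCCO2 | starting material
2 | 9-borabicyclo[3.3.1]nonane (9-BBN) | B1C2CCCC1CCC2 | starting material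
3 | 4-bromoanisole (1-bromo-4-methoxybenzene) | COc1ccc(Br)cc1 | starting material
4 | 9-[(1,4-dioxaspiro[4.5]decan-8-yl)methyl]-9-borabicyclo[3.3.1]nonane | O1CCOC12CCC(CB3C4CCCC3CCC4)CC2 | intermediate (not isolated)
5 | 8-[(4-methoxyphenyl)methyl]-1,4-dioxaspiro[4.5]decane | COc1ccc(CC2CCC3(CC2)OCCO3)cc1 | intermediate
6 | 8-[(3-bromo-4-methoxyphenyl)methyl]-1,4-dioxaspiro[4.5]decane | COc1ccc(CC2CCC3(CC2)OCCO3)cc1Br | intermediate
7 | 4-[(3-bromo-4-hydroxyphenyl)methyl]cyclohexan-1-one | O=C1CCC(Cc2ccc(O)c(Br)c2)CC1 | intermediate
8 | 2-bromo-4-[(4-oxocyclohexyl)methyl]phenyl acetate | CC(=O)Oc1ccc(CC2CCC(=O)CC2)cc1Br | intermediate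
9 | 2-bromo-4-[(3,3,5,5-tetrabromo-4-oxocyclohexyl)methyl]phenyl acetate | CC(=O)Oc1ccc(CC2CC(Br)(Br)C(=O)C(Br)(Br)C2)cc1Br | intermediate (not isolated)
10 | 2-bromo-4-[(3,5-dibromo-4-oxocyclohexa-2,5-dien-1-yl)methyl]phenyl acetate | CC(=O)Oc1ccc(CC2C=C(Br)C(=O)C(Br)=C2)cc1Br | intermediate (not isolated)
11 | 2-bromo-4-[(3,5-dibromo-4-hydroxyphenyl)methyl]phenyl acetate | CC(=O)Oc1ccc(Cc2cc(Br)c(O)c(Br)c2)cc1Br | intermediate
12 | 2-bromo-4-[(3,5-dibromo-4-hydroxyphenyl)methyl]phenol | Oc1ccc(Cc2cc(Br)c(O)c(Br)c2)cc1Br | target

Total step count: 6
Longest linear sequence: 6 steps (1 → 12)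

Steps most likely to fail

Step 5. The alpha-bromination may stall before both alpha carbons are geminally dibrominated, or the gem-dibromides may lose bromine again to HBr or bromide before elimination. Either would leave ring B with fewer than two bromines. Traces of water could also unmask ring A and expose it to bromine. The fallback aromatises first and brominates afterwards. Setting out from 8, Br2 (2 equiv) in AcOH should give 2-bromo-4-[(3,5-dibromo-4-oxocyclohexyl)methyl]phenyl acetate F1 (mixture of diastereomers). Heating F1 with LiCl in DMF should remove two HBr and give 2-bromo-4-[(4-hydroxyphenyl)methyl]phenyl acetate F2; no carbonate is used, so that no phenoxide able to take over the acetyl group is generated. Electrophilic bromination of F2 with Br2 (2 equiv) in CH2Cl2 at 0 °C should then fill only the two ortho positions of the free phenol of ring B, since its para position is blocked and ring A is deactivated. The sequence returns to the route at 11. The same closing bromination would also complete ring B in any under-brominated material from step 5.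

Step 3. The Lewis acid may promote self-condensation of the liberated ketone, or the ketal may be unmasked incompletely. The fallback separates the two deprotections and avoids the Lewis acid. Setting out from 6, nucleophilic demethylation with NaSEt in DMF at 110 °C (SN2 attack of thiolate on the methyl group, ketal stable to base) should give 2-bromo-4-[(1,4-dioxaspiro[4.5]decan-8-yl)methyl]phenol F3. Mild hydrolysis of the ketal with 1 M HCl in acetone at rt then returns to the route at 7.

Step 1. Oxidative addition to the electron-rich aryl bromide may be slow, and the alkylborane may be lost by protodeboronation before it transmetalates. The fallback replaces the organoborane by an organozinc reagent. Setting out from 1, hydroboration–oxidation (BH3·THF; then NaOH, H2O2) should give (1,4-dioxaspiro[4.5]decan-8-yl)methanol F4. An Appel reaction (I2, PPh3, imidazole, CH2Cl2) converts it into 8-(iodomethyl)-1,4-dioxaspiro[4.5]decane F5. LiCl-assisted zinc insertion (Zn dust, LiCl, THF) gives [(1,4-dioxaspiro[4.5]decan-8-yl)methyl]zinc iodide F6. Negishi coupling of F6 with 3 (Pd(OAc)2, SPhos, THF, 50 °C) returns to the route at 5.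

Further compounds
F1 | step 5 | 2-bromo-4-[(3,5-dibromo-4-oxocyclohexyl)methyl]phenyl acetate (mixture of diastereomers) | CC(=O)Oc1ccc(CC2CC(Br)C(=O)C(Br)C2)cc1Br
F2 | step 5 | 2-bromo-4-[(4-hydroxyphenyl)methyl]phenyl acetate | CC(=O)Oc1ccc(Cc2ccc(O)cc2)cc1Br
F3 | step 3 | 2-bromo-4-[(1,4-dioxaspiro[4.5]decan-8-yl)methyl]phenol | Oc1ccc(CC2CCC3(CC2)OCCO3)cc1Br
F4 | step 1 | (1,4-dioxaspiro[4.5]decan-8-yl)methanol | OCC1CCC2(CC1)OCCO2
F5 | step 1 | 8-(iodomethyl)-1,4-dioxaspiro[4.5]decane | ICC1CCC2(CC1)OCCO2
F6 | step 1 | [(1,4-dioxaspiro[4.5]decan-8-yl)methyl]zinc iodide | I[Zn]CC1CCC2(CC1)OCCO2
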